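The seven-membered ring (C1, C5–C10; C1 = angular-methyl carbon, C5 = ring-fusion CH, C6 = CHOH, C8/C9 = epoxide carbons) is cut at C7–C8 and C9–C10. A single rhodium-catalysed (5+2) cycloaddition joins a vinylcyclopropane five-carbon unit (vinyl C6=C7 on C5; cyclopropane C5–C1–C10, opening at C5–C10) to the two alkyne carbons of 1-(trimethylsilyl)propyne (C8, C9). The ring closes with its two alkenes already at C5=C6 and C8=C9, and the quaternary centre C1, set earlier, is not touched. The precursor is (1R,2R,5R)-5-methyl-1-vinylbicyclo[3.1.0]hexan-2-ol; its C4 carbinol, which first directs cyclopropanation, is kept so that it can later deliver H-5 and O-6 to the α face.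

Key step: step 4

Remark 1 (target): the target SMILES is taken as drawn, i.e. the tertiary C4 4-hydroxybenzoate with free 6-OH and an 8,9-epoxide, configuration (1R,4R,5S,6S,8R,9S).
Remark 2 (numbering): daucane atom numbers are used for all bicyclic compounds (C1 angular-methyl carbon, C2/C3 cyclopentane CH2, C4 carbinol carbon that later bears isopropyl, C5 ring-fusion carbon, C6 oxygenated CH, C7 and C10 cycloheptane CH2, C8 methyl-bearing, C9); β is the face of the C1 methyl group, α the opposite face; compounds without the isopropyl group are named as 11,12,13-trinordaucanes.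
Remark 3 (precursor design): the cycloaddition partner is used at the C4 alcohol level; the carbon skeleton and the bonds formed are unchanged, and the carbinol gives the facial control at C5=C6 that an sp2 C4 cannot (the C1 methyl and the C10 methylene flank that alkene almost symmetrically).
Remark 4 (assumption): 2-bromo-3-methylcyclopent-2-en-1-one (1) is taken as a catalogue compound.
Remark 5: in 22 and 23 the tertiary ester lies close to the free 6-OH and could migrate to it under base, so steps 13 and 14 are kept acidic or neutral.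

Step 1
Reactants: 1 2-bromo-3-methylcyclopent-2-en-1-one
Product: 2 (R)-2-bromo-3-methylcyclopent-2-en-1-ol
Conditions: (S)-2-methyl-CBS-oxazaborolidine (10 mol %), BH3·SMe2, THF, 0 °C; MeOH
Reagents that add atoms: none
Why: Corey–Bakshi–Shibata reduction: the α-bromoalkenyl arm acts as the large carbonyl substituent, so the (S)-catalyst should deliver hydride to one face and set the carbinol (future C4) as R.

Step 2
Reactants: 2 (R)-2-bromo-3-methylcyclopent-2-en-1-ol; 3 4,4,5,5-tetramethyl-2-vinyl-1,3,2-dioxaborolane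
Product: 4 (R)-3-methyl-2-vinylcyclopent-2-en-1-ol
Conditions: Pd(OAc)2 (5 mol %), SPhos (10 mol %), K3PO4, THF/H2O (10:1), 60 °C
Reagents that add atoms: none
Why: Suzuki–Miyaura coupling of the alkenyl bromide should install the vinyl group (future C6=C7) with the free hydroxyl and the carbinol configuration untouched.

Step 3
Reactants: 4 (R)-3-methyl-2-vinylcyclopent-2-en-1-ol; 5 diiodomethane
Product: 6 (1R,2R,5R)-5-methyl-1-vinylbicyclo[3.1.0]hexan-2-ol (hydroxyl cis to the cyclopropane CH2)
Conditions: Et2Zn (2.2 equiv), 5 (2.2 equiv), CH2Cl2, −10 → 0 °C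
Reagents that add atoms: none
Why: Hydroxyl-directed Simmons–Smith cyclopropanation (Furukawa reagent): the zinc alkoxide delivers CH2 (future C10) to the adjacent electron-rich tetrasubstituted ring alkene on the hydroxyl face, which sets C1 and C5 with the cyclopropane cis to OH and spares the more remote vinyl group.

Step 4
Reactants: 6 (1R,2R,5R)-5-methyl-1-vinylbicyclo[3.1.0]hexan-2-ol; 7 1-(trimethylsilyl)propyne
Product: 8 (1R,4R)-9-(trimethylsilyl)-11,12,13-trinordauca-5,8-dien-4-ol (4α-OH)
Conditions: 7 (3 equiv), [Rh(CO)2Cl]2 (5 mol %), ClCH2CH2Cl, 80 °C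
Reagents that add atoms: none
Why: After π-coordination of the vinyl group, monovalent rhodium undergoes oxidative addition into the C5–C10 bond to give a trivalent-rhodium species that holds C5–C6–C7 as an η3-allyl and C10 as a σ-alkyl; migratory insertion of 7 forms C7–C8 and reductive elimination forms C9–C10. The closest known reaction is the [Rh(CO)2Cl]2-catalysed intermolecular (5+2) cycloaddition of 1-substituted vinylcyclopropanes with alkynes. The seven-membered ring closes in the final C–C reductive elimination from an eight-membered rhodacycle, so both new bonds are made on the metal. No stereocentre is formed: C1 and C4 pass through unchanged and C5 becomes sp2. The step needs opening of C5–C10 and not C5–C1, and the methyl-bearing alkyne carbon at C7: insertion toward C10 gives the less hindered primary alkyl–rhodium bond (the alternative would need a bond to quaternary C1 and lead to a bridged ring with a bridgehead alkene), the cis hydroxyl on C4 can hold the metal on the C10 face, and the larger silyl-substituted alkyne carbon stays distal to the C7–C8 bond that forms first, so silicon ends on C9. β-Hydride elimination from the C10–rhodium bond cannot occur because C1 carries no hydrogen.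

Step 5
Reactants: 8 (1R,4R)-9-(trimethylsilyl)-11,12,13-trinordauca-5,8-dien-4-ol
Product: 10 (1R,4R,5R,6S)-4-O,6-C-(dimethylsilanediyl)-9-(trimethylsilyl)-11,12,13-trinordauc-8-en-4-ol (five-membered cyclic silyl ether O4–SiMe2–C6; H-5 α), via dimethylsilyl ether 9 (not isolated)
Conditions: (HMe2Si)2NH, 60 °C, evaporate; Pt2[(CH2=CHSiMe2)2O]3 (Karstedt catalyst, 1 mol %), toluene, 60 °C
Reagents that add atoms: 1,1,3,3-tetramethyldisilazane, C[SiH](C)N[SiH](C)C
Why: Intramolecular hydrosilylation of an allylic alcohol (5-endo): the Si–H tether on the α-oxygen at C4 can only reach C6 from the α face, and syn addition of Si–H across C5=C6 therefore sets H-5 α (trans ring fusion) and Si-6 α.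

Step 6
Reactants: 10 (1R,4R,5R,6S)-4-O,6-C-(dimethylsilanediyl)-9-(trimethylsilyl)-11,12,13-trinordauc-8-en-4-ol
Product: 11 (1R,4R,5R,6S)-4-O,6-C-(dimethylsilanediyl)-11,12,13-trinordauc-8-en-4-ol
Conditions: CF3CO2H, CH2Cl2, 0 °C; aq. NaHCO3
Reagents that add atoms: none
Why: Acid protodesilylation of a vinylsilane: ipso protonation at C9 is steered by the β-silicon-stabilised C8 cation, so the silyl group is lost with the alkene kept at C8=C9, and no allylic oxygen that could ionise is present at this stage (any ring-opened silanol formed on work-up serves equally in step 7).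

Step 7
Reactants: 11 (1R,4R,5R,6S)-4-O,6-C-(dimethylsilanediyl)-11,12,13-trinordauc-8-en-4-ol
Product: 13 (1R,5S,6S)-6-hydroxy-11,12,13-trinordauc-8-en-4-one (6α-OH; 5α-H; trans-fused), via keto silanol 12 (not isolated)
Conditions: CrO3/H2SO4/H2O (Jones reagent), acetone, 0 °C; i-PrOH, extract; then 30% H2O2, KF, KHCO3, THF/MeOH (1:1), rt
Reagents that add atoms: hydrogen peroxide, OO
Why: Chromic acid (Jones oxidation) in aqueous acetone hydrolyses the labile cyclic silyl ether and oxidises the freed C4 alcohol, so C4 and C6 are differentiated without a protecting group, and Tamao oxidation of the remaining silanol then replaces silicon at C6 by hydroxyl with retention (6α-OH, 5α-H unchanged).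

Step 8
Reactants: 13 (1R,5S,6S)-6-hydroxy-11,12,13-trinordauc-8-en-4-one
Product: 14 (1R,5S,6S)-6-(tert-butyldimethylsilyloxy)-11,12,13-trinordauc-8-en-4-one
Conditions: TBSOTf, 2,6-lutidine, CH2Cl2, −78 °C
Reagents that add atoms: tert-butyldimethylsilyl trifluoromethanesulfonate, CC(C)(C)[Si](C)(C)OS(=O)(=O)C(F)(F)F
Why: Silyl triflate silylation at −78 °C should protect the secondary 6-hydroxyl faster than the ketone can be enolised or the β-hydroxy ketone dehydrated.

Step 9
Reactants: 14 (1R,5S,6S)-6-(tert-butyldimethylsilyloxy)-11,12,13-trinordauc-8-en-4-one; 15 isopropylmagnesium chloride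
Product: 16 (1R,4R,5S,6S)-6-(tert-butyldimethylsilyloxy)dauc-8-en-4-ol (4β-OH, isopropyl α)
Conditions: CeCl3 (anhydrous, 1.5 equiv), 15 (1.5 equiv), THF, −78 → 0 °C; aq. NH4Cl
Reagents that add atoms: none
Why: Organocerium 1,2-addition (low basicity, so little enolisation or β-hydride reduction): attack on the C4 carbonyl from the α face is favoured because the β face is screened by the axial C1 methyl group of the trans-fused bicycle, which sets C4 with isopropyl α and hydroxyl β.

Step 10
Reactants: 17 4-hydroxybenzoic acid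
Product: 18 tert-butyldimethylsilyl 4-(tert-butyldimethylsilyloxy)benzoate
Conditions: TBSCl (2.2 equiv), imidazole, DMF, rt
Reagents that add atoms: tert-butyldimethylsilyl chloride, CC(C)(C)[Si](C)(C)Cl
Why: Imidazole-mediated silylation of both the phenol and the carboxylic acid gives the silyl ether/silyl ester.

Step 11
Reactants: 18 tert-butyldimethylsilyl 4-(tert-butyldimethylsilyloxy)benzoate
Product: 19 4-(tert-butyldimethylsilyloxy)benzoyl chloride
Conditions: (COCl)2, DMF (cat.), CH2Cl2, 0 °C → rt; evaporate
Reagents that add atoms: oxalyl chloride, ClC(=O)C(=O)Cl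
Why: Oxalyl chloride with catalytic DMF (Vilsmeier-type activation) converts the silyl ester directly into the acid chloride and releases the silyl chloride instead of HCl, so the aryl silyl ether should survive.

Step 12
Reactants: 16 (1R,4R,5S,6S)-6-(tert-butyldimethylsilyloxy)dauc-8-en-4-ol; 19 4-(tert-butyldimethylsilyloxy)benzoyl chloride
Product: 21 (1R,4R,5S,6S)-6-(tert-butyldimethylsilyloxy)dauc-8-en-4-yl 4-(tert-butyldimethylsilyloxy)benzoate, via lithium alkoxide 20 (not isolated)
Conditions: n-BuLi, THF, −78 °C; then 19, −78 → 0 °C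
Reagents that add atoms: none
Why: O-Acylation of a preformed lithium tertiary alkoxide with an aroyl chloride should give the hindered tertiary ester, with low temperature and the lithium counter-ion chosen to slow silyl migration from O6.

Step 13
Reactants: 21 (1R,4R,5S,6S)-6-(tert-butyldimethylsilyloxy)dauc-8-en-4-yl 4-(tert-butyldimethylsilyloxy)benzoate
Product: 22 (1R,4R,5S,6S)-6-hydroxydauc-8-en-4-yl 4-hydroxybenzoate
Conditions: HF·pyridine, pyridine, THF, 0 °C → rt
Reagents that add atoms: none
Why: Fluoride-mediated desilylation with pyridine-buffered HF removes both silyl ethers under mildly acidic conditions, under which the tertiary ester should not migrate to the freed 6-hydroxyl.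

Step 14
Reactants: 22 (1R,4R,5S,6S)-6-hydroxydauc-8-en-4-yl 4-hydroxybenzoate
Product: 23 (1R,4R,5S,6S,8R,9S)-8,9-epoxy-6-hydroxydaucan-4-yl 4-hydroxybenzoate (CNP0264773.1; 8α,9α-epoxide)
Conditions: VO(acac)2 (5 mol %), t-BuOOH (in decane), CH2Cl2, 0 °C → rt
Reagents that add atoms: tert-butyl hydroperoxide, CC(C)(C)OO
Why: Vanadium-catalysed hydroxyl-directed epoxidation: the homoallylic 6α-hydroxyl binds the vanadium alkyl peroxide and delivers oxygen to the α face of C8=C9, which sets C8 and C9.

Compound list
1 | 2-bromo-3-methylcyclopent-2-en-1-one | CC1=C(Br)C(=O)CC1 | starting material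
2 | (R)-2-bromo-3-methylcyclopent-2-en-1-ol | O[C@@H]1CCC(C)=C1Br | intermediate
3 | 4,4,5,5-tetramethyl-2-vinyl-1,3,2-dioxaborolane | C=CB1OC(C)(C)C(C)(C)O1 | starting material
4 | (R)-3-methyl-2-vinylcyclopent-2-en-1-ol | O[C@@H]1CCC(C)=C1C=C | intermediate
5 | diiodomethane | ICI | starting material
6 | (1R,2R,5R)-5-methyl-1-vinylbicyclo[3.1.0]hexan-2-ol | O[C@@H]1CC[C@]2(C)C[C@]12C=C | intermediate
7 | 1-(trimethylsilyl)propyne | CC#C[Si](C)(C)C | starting material
8 | (1R,4R)-9-(trimethylsilyl)-11,12,13-trinordauca-5,8-dien-4-ol | O[C@@H]1CC[C@]2(C)CC([Si](C)(C)C)=C(C)CC=C12 | intermediate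
9 | (1R,4R)-4-(dimethylsilyloxy)-9-(trimethylsilyl)-11,12,13-trinordauca-5,8-diene | C[SiH](C)O[C@@H]1CC[C@]2(C)CC([Si](C)(C)C)=C(C)CC=C12 | intermediate
10 | (1R,4R,5R,6S)-4-O,6-C-(dimethylsilanediyl)-9-(trimethylsilyl)-11,12,13-trinordauc-8-en-4-ol | C[Si]1(C)O[C@@H]2CC[C@]3(C)CC([Si](C)(C)C)=C(C)C[C@H]1[C@@H]23 | intermediate
11 | (1R,4R,5R,6S)-4-O,6-C-(dimethylsilanediyl)-11,12,13-trinordauc-8-en-4-ol | C[Si]1(C)O[C@@H]2CC[C@]3(C)CC=C(C)C[C@H]1[C@@H]23 | intermediate
12 | (1R,5R,6S)-6-(hydroxydimethylsilyl)-11,12,13-trinordauc-8-en-4-one | O=C1CC[C@]2(C)CC=C(C)C[C@H]([Si](C)(C)O)[C@@H]12 | intermediate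
13 | (1R,5S,6S)-6-hydroxy-11,12,13-trinordauc-8-en-4-one | O=C1CC[C@]2(C)CC=C(C)C[C@H](O)[C@@H]12 | intermediate
14 | (1R,5S,6S)-6-(tert-butyldimethylsilyloxy)-11,12,13-trinordauc-8-en-4-one | O=C1CC[C@]2(C)CC=C(C)C[C@H](O[Si](C)(C)C(C)(C)C)[C@@H]12 | intermediate
15 | isopropylmagnesium chloride | CC(C)[Mg]Cl | starting material
16 | (1R,4R,5S,6S)-6-(tert-butyldimethylsilyloxy)dauc-8-en-4-ol | CC(C)[C@]1(O)CC[C@]2(C)CC=C(C)C[C@H](O[Si](C)(C)C(C)(C)C)[C@H]21 | intermediate
17 | 4-hydroxybenzoic acid | OC(=O)c1ccc(O)cc1 | starting material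
18 | tert-butyldimethylsilyl 4-(tert-butyldimethylsilyloxy)benzoate | CC(C)(C)[Si](C)(C)OC(=O)c1ccc(O[Si](C)(C)C(C)(C)C)cc1 | intermediate
19 | 4-(tert-butyldimethylsilyloxy)benzoyl chloride | ClC(=O)c1ccc(O[Si](C)(C)C(C)(C)C)cc1 | intermediate
20 | lithium (1R,4R,5S,6S)-6-(tert-butyldimethylsilyloxy)dauc-8-en-4-olate | CC(C)[C@]1([O-])CC[C@]2(C)CC=C(C)C[C@H](O[Si](C)(C)C(C)(C)C)[C@H]21.[Li+] | intermediate
21 | (1R,4R,5S,6S)-6-(tert-butyldimethylsilyloxy)dauc-8-en-4-yl 4-(tert-butyldimethylsilyloxy)benzoate | CC(C)[C@]1(OC(=O)c2ccc(O[Si](C)(C)C(C)(C)C)cc2)CC[C@]2(C)CC=C(C)C[C@H](O[Si](C)(C)C(C)(C)C)[C@H]21 | intermediate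
22 | (1R,4R,5S,6S)-6-hydroxydauc-8-en-4-yl 4-hydroxybenzoate | CC(C)[C@]1(OC(=O)c2ccc(O)cc2)CC[C@]2(C)CC=C(C)C[C@H](O)[C@H]21 | intermediate
23 | (1R,4R,5S,6S,8R,9S)-8,9-epoxy-6-hydroxydaucan-4-yl 4-hydroxybenzoate | CC(C)[C@]1(OC(=O)c2ccc(O)cc2)CC[C@]2(C)C[C@@H]3O[C@]3(C)C[C@H](O)[C@H]21 | target

Total step count: 14. Longest linear sequence: 12 steps (steps 1–9 and 12–14).

Steps most likely to fail

1. Step 4. Rhodium may insert into the more substituted C5–C1 bond or merely isomerise the strained vinylcyclopropane to dienes, the hindered silylalkyne may insert too slowly, and rhodium hydrides may isomerise the allylic alcohol. The fallback sets out from 6 and comes back at 8. Oxidation of 6 with Dess–Martin periodinane should give (1R,5R)-5-methyl-1-vinylbicyclo[3.1.0]hexan-2-one F1, whose acyl group polarises and weakens the cyclopropane. Cycloaddition of this ketone with 7 under [Rh(CO)2Cl]2 should give (1R)-9-(trimethylsilyl)-11,12,13-trinordauca-5,8-dien-4-one F2. Catalyst-controlled reduction with (S)-2-methyl-CBS-oxazaborolidine and BH3·SMe2 should then return the 4α-alcohol 8.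

2. Step 5. Ring closure onto the hindered trisubstituted C5=C6 alkene may be slow, so that platinum hydride-mediated alkene migration or intermolecular hydrosilylation takes over. The fallback sets out from 8 and comes back at 13. Hydroxyl-directed epoxidation of 8 (VO(acac)2, t-BuOOH) should give (1R)-5α,6α-epoxy-9-(trimethylsilyl)-11,12,13-trinordauc-8-en-4α-ol F3. Dess–Martin oxidation should give (1R)-5α,6α-epoxy-9-(trimethylsilyl)-11,12,13-trinordauc-8-en-4-one F4. Brief CF3CO2H treatment should remove the vinylic silyl group to give (1R)-5α,6α-epoxy-11,12,13-trinordauc-8-en-4-one F5. SmI2 in THF/MeOH at −90 °C should open the epoxide at C5 to give 13. In this variant O-6 is still placed by the C4 hydroxyl, but H-5 comes from protonation of a samarium enolate, so a 5-epimer may have to be separated or equilibrated.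

3. Step 12. Acylation of the hindered tertiary alkoxide may stall, and the alkoxide may instead take a silyl group from O6 or from the aryl silyl ether, which would lead to acylation at the wrong oxygen. The fallback sets out from 16 and comes back at 21 without forming an alkoxide. Heating 18 with 19 should give 4-(tert-butyldimethylsilyloxy)benzoic anhydride F6. Bi(OTf)3-catalysed acylation of the neutral tertiary alcohol 16 with this anhydride (CH2Cl2, rt) should give 21.

Further compounds
F1 | step 4 | (1R,5R)-5-methyl-1-vinylbicyclo[3.1.0]hexan-2-one | O=C1CC[C@]2(C)C[C@]12C=C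
F2 | step 4 | (1R)-9-(trimethylsilyl)-11,12,13-trinordauca-5,8-dien-4-one | O=C1CC[C@]2(C)CC([Si](C)(C)C)=C(C)CC=C12
F3 | step 5 | (1R)-5α,6α-epoxy-9-(trimethylsilyl)-11,12,13-trinordauc-8-en-4α-ol | O[C@@H]1CC[C@]2(C)CC([Si](C)(C)C)=C(C)C[C@@H]3O[C@]123
F4 | step 5 | (1R)-5α,6α-epoxy-9-(trimethylsilyl)-11,12,13-trinordauc-8-en-4-one | O=C1CC[C@]2(C)CC([Si](C)(C)C)=C(C)C[C@@H]3O[C@]123
F5 | step 5 | (1R)-5α,6α-epoxy-11,12,13-trinordauc-8-en-4-one | O=C1CC[C@]2(C)CC=C(C)C[C@@H]3O[C@]123
F6 | step 12 | 4-(tert-butyldimethylsilyloxy)benzoic anhydride | CC(C)(C)[Si](C)(C)Oc1ccc(cc1)C(=O)OC(=O)c1ccc(O[Si](C)(C)C(C)(C)C)cc1
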